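(The earlier runs and the new flask are calculated for an exercise, noise included.)

The ratio I start from is Wednesday's hourly gain of target, in percent of the charge, over Saturday's, each read as a line through the origin of that run's readings.

| flask | substrate | gas phase | remark | time |
|---|---|---|---|---|
| Wednesday's | 2.4 M | 200 mM (held) | the very flask that is asked about, followed so far |  |
| Saturday's | 1.2 M | 200 mM (held) | run made earlier |  |
| flask | 2.4 M | 200 mM (held) |  | 15 h |

| run | time / h | target / % | substrate / % |
|---|---|---|---|
| Wednesday's | 0.667 | 0.3 | 99.9 |
| Wednesday's | 1.33 | 0 | 97.5 |
| Wednesday's | 2.00 | 2.5 | 98.0 |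
| Wednesday's | 2.50 | 1.7 | 96.9 |
| Saturday's | 2.00 | 1.8 | 96.1 |
| Saturday's | 5.00 | 5.9 | 94.6 |
| Saturday's | 10.0 | 9.0 | 87.8 |
| Saturday's | 15.0 | 11.4 | 86.4 |

(standard deviation of a reading: 1 percentage point)

- percent here means substrate units held: one side product counts as two
- at the start none of the gas is dissolved
- steps that have been proposed: gas phase <-> dissolved gas; substrate + dissolved gas -> target; dissolved gas + target -> over-reacted product; substrate + target -> side product; dissolved gas -> decomposed reagent

- epsilon: doubling the transfer coefficient of the gas phase, all else as stated
- theta: doubling the saturation concentration of gas phase, all else as stated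

* amount of target at 15 h, in percent of the substrate charged
* the change that raises the amount of target at 15 h, in percent of the substrate charged most ("none" if none brings more than 2 percentage points) (epsilon / theta / none)
* amount of target at 15 h, in percent of the substrate charged, after epsilon

That ratio reads 0.913. Going to logarithms, I divide its log10 by the log10 of the ratio of the two values of c(substrate), and get −0.132. I read this as the power of c(substrate) that the percent of target at a fixed time follows, the charge exponent; zero would mean target made in proportion to c(substrate), pseudo-first-order in substrate at a fixed c(dissolved gas). With a scatter of 1 percentage point on Wednesday's early readings, and with Wednesday's line ending at 2.50 h but Saturday's at 15.0 h, it is a rough reading. Scaling Saturday's 11.4% at 15.0 h by this exponent, I commit to 10.4% for the flask.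

The forecast gives 9.5%, names theta as the better change and puts epsilon at 12%, arguing “Doubling saturation doubles dissolved gas outright”.

The flask gives 11.2%; theta adds 7.3 points, and epsilon gives 11.6%.

    gas phase ⇌ dissolved gas, rate k1*(csat - [dissolved gas]) (kL = 3.30 h⁻¹)
    substrate + dissolved gas → target (k = 0.0550 L mol⁻¹ h⁻¹)
    dissolved gas + target → over-reacted product (k = 0.0900 L mol⁻¹ h⁻¹)
    substrate + target → side product (k = 0.00620 L mol⁻¹ h⁻¹)
    dissolved gas → decomposed reagent (k = 0.0830 h⁻¹)

Raised with all else held, the substrate of this flask has to reach 14.6 M before the target at 15 h has moved by 5 percentage points. For the neighbour flask at 0.60 M, the charge exponent applied to Saturday's reading gives 12.5%, and that flask holds 12.4% of target.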